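**Retrosynthetic overview**
1. Numbering: C1–C20 of the open-chain acid (C1 = lactone carbonyl; ring C6 = C5; side-chain C2'/C4'/C6' = C7/C9/C11). The dihydropyranone, the only ring of the target, is closed late by lactonization of a (Z)-5-hydroxy-2-enoate; C3–C4 comes from lithiated ethyl propiolate (a β-acylvinyl anion) opening a terminal epoxide.
2. The C7 and C11 carbinols come from ketones masked as 1,3-dithianes: C7 is reduced anti to the free C5 hydroxyl, C11 syn to the C9 hydroxyl.
3. Key step (step 2): one-flask union of a 2-silyl-1,3-dithiane (formyl dianion equivalent) with a dithianyl epoxide and (R)-epichlorohydrin through a 1,4-Brook relay. It makes C7–C8 and C6–C7, each between a masked carbonyl carbon and an epoxide carbon, and leaves the C4–C5 epoxide.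
4. The dithianyl epoxide is made in one flask from 1,3-dithiane, 1-bromononane and (S)-epichlorohydrin; C9 and C5 are bought as the two epichlorohydrins.
5. Ring order: dithianes (present from step 1, removed in step 4), epoxides (made in steps 1 and 2, opened in steps 2 and 3), dihydropyranone (step 6).

Assumption: 2-(tert-butyldimethylsilyl)-1,3-dithiane is bought as a catalogue reagent, and lithiated dithianes attack epichlorohydrin at the ring CH2 rather than at C–Cl.
Note: descriptor changes at C7 and C9 between intermediates (for example 9S in 19, 9R in 20) are CIP-priority effects only; no center is inverted once it is set.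

**Step 1**
Reactants: 1 1,3-dithiane; 2 1-bromononane; 3 (S)-epichlorohydrin
Product: 8 (S)-2-nonyl-2-(oxiran-2-ylmethyl)-1,3-dithiane, via 2-lithio-1,3-dithiane 4 (not isolated), via 2-nonyl-1,3-dithiane 5 (not isolated), via 2-lithio-2-nonyl-1,3-dithiane 6 (not isolated), via lithium chloro alkoxide 7 (not isolated)
Conditions: n-BuLi, THF, −30 °C; 2, −78 → 0 °C; n-BuLi, −20 °C; 3, −78 °C → rt
Reagents that add atoms: none
Why: One-flask Corey–Seebach double alkylation of a formyl dianion equivalent: the lithiated dithiane displaces the primary bromide, is re-metalated, and then opens (S)-epichlorohydrin at its ring CH2, after which chloro alkoxide 7 closes to the new epoxide, so no bond to the stereocenter is broken and C9 is taken over from the chiral pool.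

**Step 2**
Reactants: 8 (S)-2-nonyl-2-(oxiran-2-ylmethyl)-1,3-dithiane; 9 2-(tert-butyldimethylsilyl)-1,3-dithiane; 10 (R)-epichlorohydrin
Product: 15 2-[(S)-2-(tert-butyldimethylsilyloxy)-3-(2-nonyl-1,3-dithian-2-yl)propyl]-2-[(R)-oxiran-2-ylmethyl]-1,3-dithiane, via lithiated silyl dithiane 11 (not isolated), via silyl alkoxide 12 (not isolated), via Brook-rearranged lithio dithiane 13 (not isolated), via lithium chloro alkoxide 14 (not isolated)
Conditions: 9, t-BuLi, Et2O, −78 → −45 °C; 8, Et2O, −78 → −25 °C; then 10, HMPA, THF, −78 °C → rt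
Reagents that add atoms: none
Why: Three-component linchpin coupling driven by a solvent-gated 1,4-Brook rearrangement (anion relay): lithiated 9 opens 8 at its terminal CH2, HMPA then triggers C-to-O silyl migration in alkoxide 12 to give the new dithiane anion 13, which opens (R)-epichlorohydrin and recloses to the epoxide, so that one masked carbonyl carbon is joined twice to epoxide carbons (all electrophilic in normal polarity), C9 is protected in passing and C5 is taken over unchanged from 10.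

**Step 3**
Reactants: 15 2-[(S)-2-(tert-butyldimethylsilyloxy)-3-(2-nonyl-1,3-dithian-2-yl)propyl]-2-[(R)-oxiran-2-ylmethyl]-1,3-dithiane; 16 ethyl propiolate
Product: 18 ethyl (S)-6-{2-[(S)-2-(tert-butyldimethylsilyloxy)-3-(2-nonyl-1,3-dithian-2-yl)propyl]-1,3-dithian-2-yl}-5-hydroxyhex-2-ynoate, via ethyl 3-lithiopropiolate 17 (not isolated)
Conditions: 16, n-BuLi, THF, −78 °C; BF3·OEt2; then 15, −78 °C
Reagents that add atoms: none
Why: Yamaguchi–Hirao alkynylation: the lithium acetylide of ethyl propiolate, a β-acylvinyl anion (homoenolate-type d3) equivalent whose β-carbon is an electrophile in normal polarity, opens the BF3-activated epoxide at the unhindered CH2 (C4) without touching C5.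

**Step 4**
Reactants: 18 ethyl (S)-6-{2-[(S)-2-(tert-butyldimethylsilyloxy)-3-(2-nonyl-1,3-dithian-2-yl)propyl]-1,3-dithian-2-yl}-5-hydroxyhex-2-ynoate
Product: 19 ethyl (5S,9S)-9-(tert-butyldimethylsilyloxy)-5-hydroxy-7,11-dioxoicos-2-ynoate
Conditions: PhI(OCOCF3)2, MeCN/H2O (9:1), 0 °C
Reagents that add atoms: water, O
Why: Oxidative dithioacetal hydrolysis with a hypervalent iodine reagent (Stork conditions) frees both ketones in minutes at 0 °C, conditions that a secondary TBS ether, a free alcohol and an ynoate tolerate; no stereocenter is involved.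

**Step 5**
Reactants: 19 ethyl (5S,9S)-9-(tert-butyldimethylsilyloxy)-5-hydroxy-7,11-dioxoicos-2-ynoate
Product: 20 ethyl (5S,7R,9R)-9-(tert-butyldimethylsilyloxy)-5,7-dihydroxy-11-oxoicos-2-ynoate
Conditions: Me4NBH(OAc)3, MeCN/AcOH (1:1), −30 °C
Reagents that add atoms: none
Why: Evans–Saksena hydroxyl-directed reduction: the free C5 hydroxyl binds boron and delivers hydride intramolecularly through a chair transition state to the C7 ketone, giving the 1,3-anti diol (7R here), while the C11 ketone, flanked only by the silyl ether, has no hydroxyl to bind the reagent and is left alone.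

**Step 6**
Reactants: 20 ethyl (5S,7R,9R)-9-(tert-butyldimethylsilyloxy)-5,7-dihydroxy-11-oxoicos-2-ynoate
Product: 23 (S)-6-[(2S,4R)-2,4-dihydroxy-6-oxopentadecyl]-5,6-dihydro-2H-pyran-2-one, via (Z)-enoate 21 (not isolated), via silyl lactone 22 (not isolated)
Conditions: H2 (1 atm), Pd/CaCO3 poisoned with Pb(OAc)2, quinoline, EtOAc, rt; filter; then HF (48% aq.), MeCN, 0 °C → rt
Reagents that add atoms: none
Why: Lindlar cis-semihydrogenation gives (Z)-enoate 21, and aqueous HF then both closes the six-membered lactone from the C5 hydroxyl (the C7 hydroxyl could only form an eight-membered ring) and cleaves the TBS ether (acid-promoted lactonization and desilylation), with no stereocenter affected.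

**Step 7**
Reactants: 23 (S)-6-[(2S,4R)-2,4-dihydroxy-6-oxopentadecyl]-5,6-dihydro-2H-pyran-2-one
Product: 24 (S)-6-[(2S,4S,6S)-2,4,6-trihydroxypentadecyl]-5,6-dihydro-2H-pyran-2-one
Conditions: Et2BOMe, THF/MeOH (4:1), −78 °C; then NaBH4, −78 °C; MeOH co-evaporation
Reagents that add atoms: none
Why: Narasaka–Prasad reduction: the C9 oxygen and the C11 ketone are locked in a six-membered diethylboron chelate and NaBH4 adds hydride axially to give the 1,3-syn diol (C11, the last stereocenter), while at −78 °C the unsaturated lactone is not reduced.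

**Compound list**
1 | 1,3-dithiane | C1CSCSC1 | starting material
2 | 1-bromononane | CCCCCCCCCBr | starting material
3 | (S)-epichlorohydrin [(S)-2-(chloromethyl)oxirane] | ClC[C@@H]1CO1 | starting material
4 | 2-lithio-1,3-dithiane | [Li]C1SCCCS1 | intermediate
5 | 2-nonyl-1,3-dithiane | CCCCCCCCCC1SCCCS1 | intermediate
6 | 2-lithio-2-nonyl-1,3-dithiane | [Li]C1(CCCCCCCCC)SCCCS1 | intermediate
7 | lithium (S)-1-chloro-3-(2-nonyl-1,3-dithian-2-yl)propan-2-olate | ClC[C@@H]([O-])CC1(CCCCCCCCC)SCCCS1.[Li+] | intermediate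
8 | (S)-2-nonyl-2-(oxiran-2-ylmethyl)-1,3-dithiane | CCCCCCCCCC1(C[C@H]2CO2)SCCCS1 | intermediate
9 | 2-(tert-butyldimethylsilyl)-1,3-dithiane | CC(C)(C)[Si](C)(C)C1SCCCS1 | starting material
10 | (R)-epichlorohydrin [(R)-2-(chloromethyl)oxirane] | ClC[C@H]1CO1 | starting material
11 | 2-lithio-2-(tert-butyldimethylsilyl)-1,3-dithiane | CC(C)(C)[Si](C)(C)C1([Li])SCCCS1 | intermediate
12 | lithium (S)-1-[2-(tert-butyldimethylsilyl)-1,3-dithian-2-yl]-3-(2-nonyl-1,3-dithian-2-yl)propan-2-olate | CCCCCCCCCC1(C[C@H]([O-])CC2([Si](C)(C)C(C)(C)C)SCCCS2)SCCCS1.[Li+] | intermediate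
13 | 2-lithio-2-[(R)-2-(tert-butyldimethylsilyloxy)-3-(2-nonyl-1,3-dithian-2-yl)propyl]-1,3-dithiane | CCCCCCCCCC1(C[C@H](O[Si](C)(C)C(C)(C)C)CC2([Li])SCCCS2)SCCCS1 | intermediate
14 | lithium (R)-1-{2-[(S)-2-(tert-butyldimethylsilyloxy)-3-(2-nonyl-1,3-dithian-2-yl)propyl]-1,3-dithian-2-yl}-3-chloropropan-2-olate | CCCCCCCCCC1(C[C@H](O[Si](C)(C)C(C)(C)C)CC2(C[C@@H]([O-])CCl)SCCCS2)SCCCS1.[Li+] | intermediate
15 | 2-[(S)-2-(tert-butyldimethylsilyloxy)-3-(2-nonyl-1,3-dithian-2-yl)propyl]-2-[(R)-oxiran-2-ylmethyl]-1,3-dithiane | CCCCCCCCCC1(C[C@H](O[Si](C)(C)C(C)(C)C)CC2(C[C@@H]3CO3)SCCCS2)SCCCS1 | intermediate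
16 | ethyl propiolate (ethyl prop-2-ynoate) | C#CC(=O)OCC | starting material
17 | ethyl 3-lithioprop-2-ynoate | [Li]C#CC(=O)OCC | intermediate
18 | ethyl (S)-6-{2-[(S)-2-(tert-butyldimethylsilyloxy)-3-(2-nonyl-1,3-dithian-2-yl)propyl]-1,3-dithian-2-yl}-5-hydroxyhex-2-ynoate | CCCCCCCCCC1(C[C@H](O[Si](C)(C)C(C)(C)C)CC2(C[C@@H](O)CC#CC(=O)OCC)SCCCS2)SCCCS1 | intermediate
19 | ethyl (5S,9S)-9-(tert-butyldimethylsilyloxy)-5-hydroxy-7,11-dioxoicos-2-ynoate | CCCCCCCCCC(=O)C[C@H](O[Si](C)(C)C(C)(C)C)CC(=O)C[C@@H](O)CC#CC(=O)OCC | intermediate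
20 | ethyl (5S,7R,9R)-9-(tert-butyldimethylsilyloxy)-5,7-dihydroxy-11-oxoicos-2-ynoate | CCCCCCCCCC(=O)C[C@H](O[Si](C)(C)C(C)(C)C)C[C@H](O)C[C@@H](O)CC#CC(=O)OCC | intermediate
21 | ethyl (2Z,5S,7R,9R)-9-(tert-butyldimethylsilyloxy)-5,7-dihydroxy-11-oxoicos-2-enoate | CCCCCCCCCC(=O)C[C@H](O[Si](C)(C)C(C)(C)C)C[C@H](O)C[C@@H](O)C/C=C\C(=O)OCC | intermediate
22 | (S)-6-[(2R,4R)-4-(tert-butyldimethylsilyloxy)-2-hydroxy-6-oxopentadecyl]-5,6-dihydro-2H-pyran-2-one | CCCCCCCCCC(=O)C[C@H](O[Si](C)(C)C(C)(C)C)C[C@H](O)C[C@@H]1CC=CC(=O)O1 | intermediate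
23 | (S)-6-[(2S,4R)-2,4-dihydroxy-6-oxopentadecyl]-5,6-dihydro-2H-pyran-2-one | CCCCCCCCCC(=O)C[C@H](O)C[C@H](O)C[C@@H]1CC=CC(=O)O1 | intermediate
24 | (S)-6-[(2S,4S,6S)-2,4,6-trihydroxypentadecyl]-5,6-dihydro-2H-pyran-2-one | CCCCCCCCC[C@H](O)C[C@H](O)C[C@H](O)C[C@@H]1CC=CC(=O)O1 | target

**Totals and risks**
Total step count: 7. Longest linear sequence: 7 steps (1 → 24); 9, 10 and 16 are bought.

The three steps most likely to fail:

Step 2 (three-component relay coupling). The risks are premature or incomplete silyl migration, double addition to 8, and some direct chloride displacement on 10, which would erode C5. The fallback gives up the relay and makes the same two bonds by separate dithiane alkylations with a separate silylation. It sets out from 8: opening with 2-lithio-1,3-dithiane 4 (THF, −78 → −20 °C) gives (R)-1-(1,3-dithian-2-yl)-3-(2-nonyl-1,3-dithian-2-yl)propan-2-ol F1. Silylation (TBSOTf, 2,6-lutidine, CH2Cl2) gives 2-[(R)-2-(tert-butyldimethylsilyloxy)-3-(2-nonyl-1,3-dithian-2-yl)propyl]-1,3-dithiane F2. Metalation of F2 (t-BuLi, THF/HMPA, −78 °C, which gives anion 13) and alkylation with 10 bring the route back at 15.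

Step 3 (propiolate opening). The risks are sulfur participation when BF3 activates an epoxide next to two dithianes, and the thermal lability of lithiated ethyl propiolate. The fallback uses a different nucleophile without any Lewis acid, the dianion of propiolic acid. It sets out from 15: propiolic acid with n-BuLi (2 equiv) in THF/HMPA, −45 °C → rt, gives (S)-6-{2-[(S)-2-(tert-butyldimethylsilyloxy)-3-(2-nonyl-1,3-dithian-2-yl)propyl]-1,3-dithian-2-yl}-5-hydroxyhex-2-ynoic acid F3. Esterification (EtI, K2CO3, DMF) brings the route back at 18.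

Step 7 (last reduction on the lactone). The risks are hydride and alkoxide acting on the hydroxy-substituted unsaturated lactone (conjugate reduction, oxa-Michael closure by the C7 hydroxyl), hemiketal formation, and boron removal from the triol. The fallback sets the last stereocenter before the ring exists. It sets out from 20: desilylation (HF aq., MeCN) gives ethyl (5S,7R,9R)-5,7,9-trihydroxy-11-oxoicos-2-ynoate F4. Reduction (Et2BOMe, NaBH4, THF/MeOH, −78 °C) gives ethyl (5S,7R,9S,11S)-5,7,9,11-tetrahydroxyicos-2-ynoate F5. Semihydrogenation (H2, Pd/CaCO3 poisoned with Pb(OAc)2, quinoline, EtOAc) gives ethyl (2Z,5S,7R,9S,11S)-5,7,9,11-tetrahydroxyicos-2-enoate F6, and lactonization (PPTS, CH2Cl2) brings the route back at 24.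

**Further compounds**
F1 | step 2 | (R)-1-(1,3-dithian-2-yl)-3-(2-nonyl-1,3-dithian-2-yl)propan-2-ol | CCCCCCCCCC1(C[C@H](O)CC2SCCCS2)SCCCS1
F2 | step 2 | 2-[(R)-2-(tert-butyldimethylsilyloxy)-3-(2-nonyl-1,3-dithian-2-yl)propyl]-1,3-dithiane | CCCCCCCCCC1(C[C@H](O[Si](C)(C)C(C)(C)C)CC2SCCCS2)SCCCS1
F3 | step 3 | (S)-6-{2-[(S)-2-(tert-butyldimethylsilyloxy)-3-(2-nonyl-1,3-dithian-2-yl)propyl]-1,3-dithian-2-yl}-5-hydroxyhex-2-ynoic acid | CCCCCCCCCC1(C[C@H](O[Si](C)(C)C(C)(C)C)CC2(C[C@@H](O)CC#CC(=O)O)SCCCS2)SCCCS1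
F4 | step 7 | ethyl (5S,7R,9R)-5,7,9-trihydroxy-11-oxoicos-2-ynoate | CCCCCCCCCC(=O)C[C@H](O)C[C@H](O)C[C@@H](O)CC#CC(=O)OCC
F5 | step 7 | ethyl (5S,7R,9S,11S)-5,7,9,11-tetrahydroxyicos-2-ynoate | CCCCCCCCC[C@H](O)C[C@H](O)C[C@H](O)C[C@@H](O)CC#CC(=O)OCC
F6 | step 7 | ethyl (2Z,5S,7R,9S,11S)-5,7,9,11-tetrahydroxyicos-2-enoate | CCCCCCCCC[C@H](O)C[C@H](O)C[C@H](O)C[C@@H](O)C/C=C\C(=O)OCC
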